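**The yardstick.** This reckoning is built on how long the solid substrate lasts, since what has reacted at 15 h is the charge less what is still solid or dissolved.

- beta: solid substrate 0.10 M; acid 0.010 M; scavenger 0.050 M; the very flask that is asked about, followed so far
- flask: solid substrate 0.10 M; acid 0.0100 M; scavenger 0.0500 M; time 15 h

beta run (percent of the solid substrate charged)

| time / h | solid substrate / % | product / % |
|---|---|---|
| 0.500 | 97 | 0 |
| 1.00 | 89 | 2 |
| 1.50 | 85 | 3 |
| 2.00 | 80 | 7 |
| 2.50 | 77 | 4 |
| 3.00 | 71 | 6 |

(scatter of a reading: 2 percentage points)

* part of the solid substrate that has reacted (what has only dissolved counts as not reacted) at 15 h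
* pH of the solution at 15 h

- acid is the free proton; pH is minus the decimal logarithm of its molar concentration
- solid, in amounts per volume of the solution: solid substrate
- at the start none of the solid substrate is in solution
- what has only dissolved of solid substrate counts as not reacted
- what has gone from starting material into another species counts as reacted, even if it can come back

**Feed first.** Suppose dissolving were the one process. The beta flask, the one asked about, has lost 29.0 % of its solid by 3.00 h, so at that pace the solid lasts 10.3 h: the emptying time. This is shorter than 15 h, so the ceiling on the answer is the whole charge.

**Then drain.** The dissolved pool at 3.00 h is what has left the solid minus the product, 23.0 %. Taking that pool as a rising line, the product reading gives a pseudo-first-order drain constant of 0.174 h⁻¹, a rough reading given the scatter. A steady feed against this drain leaves 46.4 % dissolved at emptying. The pool then decays until 15 h, which lowers the ceiling to 79.4 % reacted.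

**Acid balance.** Acid is charged in the smallest amount, at 10.0 % of the solid substrate. Spent one to one, it could not carry the reckoned 79.4 %. This reckoning therefore takes it as a catalyst, with [acid] staying at 0.0100 M, which leaves the drain unchanged and gives pH 2.00.

**The result.** The forecast gives 68 % and, on the guess that “the scavenger mops up acid released by the reaction”, pH 1.7; it differs from this reckoning on both. The flask gives 90.7 % and pH 2.00, so the reckoned conversion is 11 percentage points low and the reckoned pH holds.

    starting material + weak acid ⇌ idle adduct, settled at all times (K = 800 M⁻¹)
    solid substrate ⇌ starting material, rate k2*(cs2 - [starting material]) while solid is left; crystals form when [starting material] > cs2 (solubility = 0.0690 M, k = 0.160 h⁻¹)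
    weak acid ⇌ conjugate base + acid, settled at all times (K = 4.00 × 10⁻¹⁰ M)
    starting material + acid → weak acid + acid + product (k = 22.0 M⁻¹ h⁻¹)
    starting material → weak acid + product (k = 0.0290 h⁻¹)
    starting material ⇌ dormant form (K = 0.490, k = 0.0220 h⁻¹)
    weak acid + scavenger → scavenged by-product (k = 28.0 M⁻¹ h⁻¹)

**Feed against drain.** In the beta flask, half of the dissolving up to the asked time is done by 5.56 h, and half of the turnover of the acid step by 7.95 h, which is 2.39 h later. At 15.0 h that flask holds 0 % solid substrate and 9.30 % starting material. The neighbour read at 4.0 h, reckoned by the same emptying time at 61.2 % solid substrate, holds 63.0 %; the neighbour read at 10 h, reckoned at 3.33 %, holds 14.1 %.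

Readings and results stem from a simulated flask for an exercise, noise included.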